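**Retrosynthetic overview**

1. Target 11 comes from 10 by freeing O-3 last: Zn in acetic acid removes a 2,2,2-trichloroethyl (Troc) carbonate, so the 1,2-diacyl-sn-glycerol never meets base.
2. 10 comes from 9 in the key step. The acyl group is a β-monocyclofarnesoate whose only ring, ring A (C1' = alkene carbon bearing the side chain, C2' = alkene carbon bearing the methyl, C6' = gem-dimethyl carbon), is the folded tail of a farnesoate (farnesyl C6, C7, C11). The C1'–C6' bond (farnesyl C6–C11) is therefore made by proton-initiated cation–olefin cyclisation of the fully acylated farnesoyl glyceride.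
3. 9 comes from alcohol 8 and acid 3 by esterification at O-2; acid 3 comes from (2E,6E)-farnesol 1 by two oxidations.
4. 8 comes from (S)-solketal 4 and TrocCl 5: carbonate on the free hydroxyl (the later free O-3), acetonide off, acetate on the primary hydroxyl. The single stereocentre (glycerol C2) is bought and no bond to it is ever broken.
5. Ring order: ring A only, closed in step 7.

Key step: step 7

Remark: the target is read as 1-O-acetyl-2-O-[(2E)-β-monocyclofarnesoyl]-sn-glycerol, (S) at glycerol C2, and farnesol is taken as bought in pure (2E,6E) form; the Troc-bearing intermediates have the same spatial arrangement but are named (R) because the carbonate arm outranks the acetate arm.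

**Route**

Step 1
Reactants: 1 (2E,6E)-farnesol
Product: 2 (2E,6E)-farnesal
Conditions: TEMPO (2,2,6,6-tetramethylpiperidin-1-oxyl, 10 mol %), PhI(OAc)2 (1.1 equiv), CH2Cl2, rt
Reagents that add atoms: none
Why: The TEMPO/PhI(OAc)2 (oxoammonium) oxidation of a primary allylic alcohol stops at the aldehyde and, being neither acidic nor basic enough to isomerise an enal, should carry the 2E and 6E alkenes through unchanged.

Step 2
Reactants: 2 (2E,6E)-farnesal
Product: 3 (2E,6E)-farnesoic acid
Conditions: NaClO2, NaH2PO4, 2-methyl-2-butene (large excess), t-BuOH/H2O, 0 °C to rt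
Reagents that add atoms: sodium chlorite, [Na+].[O-]Cl=O
Why: The Pinnick oxidation turns the enal into the acid without touching the conjugated 2E alkene, while the excess of 2-methyl-2-butene removes the hypochlorous acid that would otherwise attack the two isolated alkenes.

Step 3
Reactants: 4 (S)-solketal (1,2-O-isopropylidene-sn-glycerol); 5 2,2,2-trichloroethyl chloroformate
Product: 6 1,2-O-isopropylidene-3-O-(2,2,2-trichloroethoxycarbonyl)-sn-glycerol
Conditions: pyridine, CH2Cl2, 0 °C
Reagents that add atoms: none
Why: Carbonate formation by acylation of the primary hydroxyl with the chloroformate is fast at 0 °C, leaves the acetonide intact and breaks no bond at the stereocentre, so the configuration of (S)-solketal is carried over unchanged.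

Step 4
Reactants: 6 1,2-O-isopropylidene-3-O-Troc-sn-glycerol
Product: 7 3-O-(2,2,2-trichloroethoxycarbonyl)-sn-glycerol
Conditions: sulfonic acid resin Amberlyst 15 (H+ form), MeOH/H2O (9:1), rt; filter, evaporate below 30 °C
Reagents that add atoms: none
Why: Acid-catalysed hydrolysis of the isopropylidene acetal on the resin frees the two hydroxyls without involving the stereocentre, and because the resin is simply filtered off the diol never meets base, which could make O-2 close on the carbonate or shift it.

Step 5
Reactants: 7 3-O-Troc-sn-glycerol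
Product: 8 1-O-acetyl-3-O-(2,2,2-trichloroethoxycarbonyl)-sn-glycerol
Conditions: AcCl (1.05 equiv), 2,4,6-collidine, CH2Cl2, −78 °C
Reagents that add atoms: acetyl chloride, CC(=O)Cl
Why: Kinetic acylation with acetyl chloride and the hindered weak base collidine at −78 °C discriminates the primary hydroxyl from the secondary one, which is flanked by two substituted carbons, and collidine is too weak a base to promote attack of O-2 on the neighbouring carbonate.

Step 6
Reactants: 8 1-O-acetyl-3-O-Troc-sn-glycerol; 3 (2E,6E)-farnesoic acid
Product: 9 1-O-acetyl-2-O-[(2E,6E)-farnesoyl]-3-O-(2,2,2-trichloroethoxycarbonyl)-sn-glycerol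
Conditions: DCC (N,N'-dicyclohexylcarbodiimide), DMAP (4-dimethylaminopyridine, 0.1 equiv), CH2Cl2, 0 °C to rt
Reagents that add atoms: none
Why: Steglich esterification acylates the remaining secondary hydroxyl with retention because the C2–O bond is never broken, and low temperature with only catalytic DMAP is chosen to keep the 2E enoate from isomerising or deconjugating and the primary acetate from shifting.

Step 7
Reactants: 9 1-O-acetyl-2-O-[(2E,6E)-farnesoyl]-3-O-Troc-sn-glycerol
Product: 10 1-O-acetyl-2-O-[(2E)-β-monocyclofarnesoyl]-3-O-(2,2,2-trichloroethoxycarbonyl)-sn-glycerol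
Conditions: ClSO3H (5 equiv), 2-nitropropane, −78 °C, 15–20 min; Et3N in hexane, −78 °C; chromatography on AgNO3-impregnated silica
Reagents that add atoms: none
Why: Protonation of the terminal trisubstituted alkene at C10, assisted by the C6=C7 alkene, forms the C6–C11 bond (C1'–C6' of the target) in a chair-like 6-endo-trig closure with respect to the C6=C7 alkene and leaves a tertiary cation on C7, and loss of the proton on C6 then gives the tetrasubstituted alkene of ring A. The closest known reaction is the low-temperature strong-acid cation–olefin cyclisation of farnesyl acetate and of farnesoic esters, here run on a glycerol triester. No stereocentre is created, because the sp3 centre that appears at C6 is erased by the proton loss, and the glycerol C2 centre is remote and carries three acylated oxygens, so it should neither epimerise nor exchange acyl groups at −78 °C. The selectivity that matters is arrest after one ring: a second closure would need the α-carbon of the conjugated ester as nucleophile, which is the least electron-rich alkene in the molecule and is further deactivated by O-protonation in the excess acid, so it is expected to be much slower than the first closure and is denied time by the short contact at −78 °C and the cold amine quench. The position of the new alkene is the second issue: reversible proton loss and re-protonation in the acid should favour the most substituted C6=C7 isomer, and any trisubstituted or exocyclic isomer is to be removed on the silver-loaded silica and passed through the same conditions again.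

Step 8
Reactants: 10 1-O-acetyl-2-O-[(2E)-β-monocyclofarnesoyl]-3-O-Troc-sn-glycerol
Product: 11 1-O-acetyl-2-O-[(2E)-β-monocyclofarnesoyl]-sn-glycerol (CNP0305511.1)
Conditions: Zn dust (activated), AcOH/THF, 0 °C to rt; filter, cold neutral work-up, rapid chromatography on boric acid-impregnated silica
Reagents that add atoms: none
Why: Reductive β-elimination of the 2,2,2-trichloroethyl carbonate by zinc (loss of 1,1-dichloroethene and CO2) frees O-3 in an acidic medium in which neither the enoate on O-2 nor the acetate on O-1 should migrate, and zinc in acetic acid does not reduce the β,β-disubstituted enoate or the tetrasubstituted ring alkene.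

**Compound list**

1 | (2E,6E)-farnesol, (2E,6E)-3,7,11-trimethyldodeca-2,6,10-trien-1-ol | CC(C)=CCC/C(C)=C/CC/C(C)=C/CO | starting material
2 | (2E,6E)-farnesal | CC(C)=CCC/C(C)=C/CC/C(C)=C/C=O | intermediate
3 | (2E,6E)-farnesoic acid | CC(C)=CCC/C(C)=C/CC/C(C)=C/C(=O)O | intermediate
4 | (S)-solketal, 1,2-O-isopropylidene-sn-glycerol | CC1(C)OC[C@H](CO)O1 | starting material
5 | 2,2,2-trichloroethyl chloroformate (TrocCl) | ClC(=O)OCC(Cl)(Cl)Cl | starting material
6 | [(4R)-2,2-dimethyl-1,3-dioxolan-4-yl]methyl 2,2,2-trichloroethyl carbonate (1,2-O-isopropylidene-3-O-Troc-sn-glycerol) | CC1(C)OC[C@H](COC(=O)OCC(Cl)(Cl)Cl)O1 | intermediate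
7 | (2R)-2,3-dihydroxypropyl 2,2,2-trichloroethyl carbonate (3-O-Troc-sn-glycerol) | OC[C@H](COC(=O)OCC(Cl)(Cl)Cl)O | intermediate
8 | (2R)-3-acetoxy-2-hydroxypropyl 2,2,2-trichloroethyl carbonate (1-O-acetyl-3-O-Troc-sn-glycerol) | CC(=O)OC[C@H](COC(=O)OCC(Cl)(Cl)Cl)O | intermediate
9 | 1-O-acetyl-2-O-[(2E,6E)-farnesoyl]-3-O-Troc-sn-glycerol, (R) at glycerol C2 | CC(=O)OC[C@H](COC(=O)OCC(Cl)(Cl)Cl)OC(=O)/C=C(\C)CC/C=C(\C)CCC=C(C)C | intermediate
10 | 1-O-acetyl-2-O-[(2E)-3-methyl-5-(2,6,6-trimethylcyclohex-1-en-1-yl)pent-2-enoyl]-3-O-Troc-sn-glycerol, (R) at glycerol C2 | CC(=O)OC[C@H](COC(=O)OCC(Cl)(Cl)Cl)OC(=O)/C=C(\C)CCC1=C(C)CCCC1(C)C | intermediate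
11 | (2S)-1-acetoxy-3-hydroxypropan-2-yl (2E)-3-methyl-5-(2,6,6-trimethylcyclohex-1-en-1-yl)pent-2-enoate (CNP0305511.1) | CC(=O)OC[C@H](CO)OC(=O)/C=C(\C)CCC1=C(C)CCCC1(C)C | target

**Step count**

Total: 8 steps. Longest linear sequence: 6 steps (4 to 11 through steps 3, 4, 5, 6, 7, 8); the acid branch 1 to 3 (steps 1 and 2) joins at step 6.

**Steps most likely to fail**

Step 7. The cascade may not stop after ring A: if the cation on C2' lives long enough, the α-carbon of the conjugated ester can close a second ring. Proton loss may also occur from the ring methylene or the methyl group instead of from C1', the 2E alkene may isomerise in the protonated enoate, and acyl groups could be shuffled on glycerol through acyloxonium ions if the mixture warms. The fallback buys ring A ready-made and sets out from alcohol 8. Commercial dihydro-β-ionone, 4-(2,6,6-trimethylcyclohex-1-en-1-yl)butan-2-one, is olefinated with triethyl phosphonoacetate and NaH in THF (Horner–Wadsworth–Emmons) to give ethyl (2E)-3-methyl-5-(2,6,6-trimethylcyclohex-1-en-1-yl)pent-2-enoate F1, the 2Z isomer being removed by chromatography. Saponification with KOH in aqueous ethanol should give (2E)-3-methyl-5-(2,6,6-trimethylcyclohex-1-en-1-yl)pent-2-enoic acid F2, which is coupled with 8 under the DCC/DMAP conditions of step 6. The fallback comes back to the route at compound 10.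

Step 8. The enoate on O-2 may migrate to the freed primary O-3 during the reduction, the work-up or on silica, and the reduction may stall at a partly dechlorinated carbonate. The fallback changes the O-3 protecting group to a levulinate, which is removed by buffered hydrazine instead of by a metal, and sets out from (S)-solketal 4. Levulinic acid with DCC/DMAP should give 3-O-levulinoyl-1,2-O-isopropylidene-sn-glycerol F3, the acid resin of step 4 gives 3-O-levulinoyl-sn-glycerol F4, and AcCl/collidine at −78 °C gives 1-O-acetyl-3-O-levulinoyl-sn-glycerol F5. Esterification with acid 3 gives 1-O-acetyl-2-O-[(2E,6E)-farnesoyl]-3-O-levulinoyl-sn-glycerol F6, and the cyclisation conditions of step 7 give 1-O-acetyl-2-O-[(2E)-β-monocyclofarnesoyl]-3-O-levulinoyl-sn-glycerol F7. Hydrazine acetate in pyridine/acetic acid at rt then removes the levulinate and the fallback comes back to the route at compound 11.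

Step 6. Acylation of the hindered secondary hydroxyl with a conjugated, β,β-disubstituted acid may be slow enough for the acetate to shift from O-1 to O-2 under DMAP, or for O-2 to attack the carbonate, so that the farnesoyl group ends on the wrong oxygen. The fallback reverses the order of acylation and sets out from diol 7. TBSCl and imidazole in CH2Cl2 at 0 °C should silylate the primary hydroxyl to give 1-O-(tert-butyldimethylsilyl)-3-O-Troc-sn-glycerol F8, which has no acyl group that can shift. Esterification with acid 3 (DCC/DMAP) gives 2-O-[(2E,6E)-farnesoyl]-1-O-(tert-butyldimethylsilyl)-3-O-Troc-sn-glycerol F9, and HF·pyridine in THF at 0 °C gives 2-O-[(2E,6E)-farnesoyl]-3-O-Troc-sn-glycerol F10. This is acetylated at once with AcCl/collidine at low temperature, and the fallback comes back to the route at compound 9.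

**Further compounds**

F1 | step 7 | ethyl (2E)-3-methyl-5-(2,6,6-trimethylcyclohex-1-en-1-yl)pent-2-enoate | CCOC(=O)/C=C(\C)CCC1=C(C)CCCC1(C)C
F2 | step 7 | (2E)-3-methyl-5-(2,6,6-trimethylcyclohex-1-en-1-yl)pent-2-enoic acid | OC(=O)/C=C(\C)CCC1=C(C)CCCC1(C)C
F3 | step 8 | 3-O-levulinoyl-1,2-O-isopropylidene-sn-glycerol | CC1(C)OC[C@H](COC(=O)CCC(C)=O)O1
F4 | step 8 | 3-O-levulinoyl-sn-glycerol | OC[C@H](COC(=O)CCC(C)=O)O
F5 | step 8 | 1-O-acetyl-3-O-levulinoyl-sn-glycerol | CC(=O)OC[C@H](COC(=O)CCC(C)=O)O
F6 | step 8 | 1-O-acetyl-2-O-[(2E,6E)-farnesoyl]-3-O-levulinoyl-sn-glycerol | CC(=O)OC[C@H](COC(=O)CCC(C)=O)OC(=O)/C=C(\C)CC/C=C(\C)CCC=C(C)C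
F7 | step 8 | 1-O-acetyl-2-O-[(2E)-β-monocyclofarnesoyl]-3-O-levulinoyl-sn-glycerol | CC(=O)OC[C@H](COC(=O)CCC(C)=O)OC(=O)/C=C(\C)CCC1=C(C)CCCC1(C)C
F8 | step 6 | 1-O-(tert-butyldimethylsilyl)-3-O-Troc-sn-glycerol | CC(C)(C)[Si](C)(C)OC[C@H](COC(=O)OCC(Cl)(Cl)Cl)O
F9 | step 6 | 2-O-[(2E,6E)-farnesoyl]-1-O-(tert-butyldimethylsilyl)-3-O-Troc-sn-glycerol | CC(C)(C)[Si](C)(C)OC[C@H](COC(=O)OCC(Cl)(Cl)Cl)OC(=O)/C=C(\C)CC/C=C(\C)CCC=C(C)C
F10 | step 6 | 2-O-[(2E,6E)-farnesoyl]-3-O-Troc-sn-glycerol | OC[C@H](COC(=O)OCC(Cl)(Cl)Cl)OC(=O)/C=C(\C)CC/C=C(\C)CCC=C(C)C
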